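**Retrosynthetic overview**

1. Euglobal G3 ⇒ 5',7'-dioxygenated spirochroman (C6' isovaleryl by Friedel–Crafts acylation, C8' formyl via the C8' bromide) ⇒ spirochroman-4'-one (removal of the C4' oxygen). Unprimed locants are those of the pinane unit, primed locants those of the chroman.
2. Spirochromanone ⇒ aryl ynone carrying a cyclobutyl xanthate: in one pot a radical closes the pinane C1–C2 bond (cyclobutyl radical onto the ynone β-carbon), then the ortho phenoxide adds to the same carbon (oxa-Michael).
3. Ynone ⇒ terminal alkyne + silyl-protected 2-hydroxy-4,6-bis(benzyloxy)benzaldehyde; alkyne ⇒ (+)-nopinone by Baeyer–Villiger oxidation (moves the oxygen onto C1 as radical handle, keeps C5) and lactol alkynylation.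
4. Ring order: cyclobutane (chiral pool) and benzene ring (bought) → six-membered carbocycle of the bicyclo[3.1.1]heptane (key step) → pyran ring (same pot).
5. Enabling feature: the spiro carbon is both C2 of the pinane six-membered ring and C2' of the pyran ring, two bonds from benzylic C4'. With C4' as a ketone it is the β-carbon of an ortho-hydroxyaryl ynone/enone and accepts first the C1 radical, then the phenol oxygen. C1 and C5 are 1,3-cis on the cyclobutane, and the C6 gem-dimethyl bridge leaves only the C7 face of C2 open.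

Key step: step 8

Remark: (1R,5S)-(+)-nopinone and 3,5-bis(benzyloxy)phenol are taken as purchasable; alkoxides, the lithium acetylide and the aryllithium that exist only between two additions are not numbered.

**Route**

Step 1
Reactants: 1 (1R,5S)-(+)-nopinone
Product: 2 (1R,6S)-7,7-dimethyl-2-oxabicyclo[4.1.1]octan-3-one
Conditions: mCPBA, NaHCO3, CH2Cl2, 0 °C → rt
Reagents that add atoms: 3-chloroperoxybenzoic acid (mCPBA), O=C(OO)c1cccc(Cl)c1
Why: Baeyer–Villiger oxidation in which the more substituted bridgehead carbon C1 should migrate in preference to the C3 methylene, with retention, so that the old C1–C2 bond becomes a C1–O bond cis to the C5 side chain and C2 becomes the lactone carbonyl.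

Step 2
Reactants: 2 Baeyer–Villiger lactone
Product: 4 (1R,3S)-3-(but-3-yn-1-yl)-2,2-dimethylcyclobutan-1-ol, via lactol 3 (not isolated)
Conditions: i-Bu2AlH, CH2Cl2, −78 °C; then MeOH, K2CO3, dimethyl (1-diazo-2-oxopropyl)phosphonate, −78 °C → rt
Reagents that add atoms: Bestmann–Ohira reagent, dimethyl (1-diazo-2-oxopropyl)phosphonate, CC(=O)C(=[N+]=[N-])P(=O)(OC)OC
Why: Partial reduction to the lactol (open hydroxy aldehyde form) followed by Seyferth–Gilbert homologation with the Bestmann–Ohira reagent should give the terminal alkyne without touching either stereocentre.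

Step 3
Reactants: 4 cis-alkynyl cyclobutanol
Product: 5 O-[(1R,3S)-3-(but-3-yn-1-yl)-2,2-dimethylcyclobutyl] S-methyl carbonodithioate
Conditions: NaH, imidazole (cat.), THF, 0 °C; CS2; then MeI, 0 °C → rt
Reagents that add atoms: carbon disulfide, S=C=S; iodomethane, CI
Why: Standard xanthate formation on the secondary alkoxide installs the Barton–McCombie radical precursor, and the much less acidic terminal alkyne should be left alone.

Step 4
Reactants: 6 3,5-bis(benzyloxy)phenol
Product: 7 2,4-bis(benzyloxy)-6-hydroxybenzaldehyde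
Conditions: MgCl2, Et3N, (CH2O)n, MeCN, reflux
Reagents that add atoms: paraformaldehyde (as formaldehyde), C=O
Why: Magnesium phenoxide-directed ortho-formylation is ortho-specific and the two ortho positions of the symmetric phenol are equivalent, so a single salicylaldehyde should result.

Step 5
Reactants: 7 2,4-bis(benzyloxy)-6-hydroxybenzaldehyde
Product: 8 2,4-bis(benzyloxy)-6-[(triisopropylsilyl)oxy]benzaldehyde
Conditions: i-Pr3SiOTf, 2,6-lutidine, CH2Cl2, 0 °C → rt
Reagents that add atoms: triisopropylsilyl triflate, CC(C)[Si](C(C)C)(C(C)C)OS(=O)(=O)C(F)(F)F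
Why: Silylation of the chelated phenol with the reactive silyl triflate masks the future ring oxygen as a fluoride-labile ether that should survive acetylide addition, oxidation and radical conditions.

Step 6
Reactants: 5 xanthate alkyne; 8 silyl-protected aldehyde
Product: 9 propargylic alcohol O-[(1R,3S)-3-{5-[2,4-bis(benzyloxy)-6-(triisopropylsilyloxy)phenyl]-5-hydroxypent-3-yn-1-yl}-2,2-dimethylcyclobutyl] S-methyl carbonodithioate (both carbinol epimers)
Conditions: 5, LiN(SiMe3)2, THF, −78 °C; then 8, −78 → −40 °C; AcOH quench at −78 °C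
Reagents that add atoms: none
Why: Lithium acetylide addition to the non-enolisable aldehyde with a hindered, non-nucleophilic amide base should spare the xanthate, the cold acid quench forestalls silyl migration to the new alkoxide, and the new carbinol centre needs no control because it is oxidised next.

Step 7
Reactants: 9 propargylic alcohol
Product: 10 aryl ynone O-[(1R,3S)-3-{5-[2,4-bis(benzyloxy)-6-(triisopropylsilyloxy)phenyl]-5-oxopent-3-yn-1-yl}-2,2-dimethylcyclobutyl] S-methyl carbonodithioate
Conditions: MnO2 (activated, excess), CH2Cl2, rt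
Reagents that add atoms: none
Why: Manganese dioxide oxidises only the benzylic–propargylic alcohol and should leave the xanthate, the benzyl ethers and the silyl ether untouched.

Step 8
Reactants: 10 aryl ynone xanthate
Product: 13 (1R,2R,5S)-5',7'-bis(benzyloxy)-6,6-dimethylspiro[bicyclo[3.1.1]heptane-2,2'-chroman]-4'-one, via silyl enone 11 (not isolated), via hydroxy enone 12 (not isolated)
Conditions: (Me3Si)3SiH, AIBN (syringe pump), PhMe (0.005 M), 85 °C; then Bu4NF, THF, 0 °C; AcOH
Reagents that add atoms: none
Why: The silyl radical adds to the thiocarbonyl sulfur, the adduct fragments to the secondary cyclobutyl radical at C1, this radical attacks the β-carbon of the ynone (the future spiro carbon C2) and the α-keto vinyl radical takes hydrogen from the silane to give 11; fluoride then unmasks the ortho phenoxide 12, which adds to the same carbon. The closest known reaction types are the Barton–McCombie-initiated Giese cyclisation of alkyl radicals onto alkynones and the oxa-Michael closure of ortho-hydroxyaryl β,β-dialkyl enones that ends the Kabbe chromanone synthesis. The six-membered carbocycle of the bicyclo[3.1.1]heptane closes 6-exo-dig across the 1,3-positions of the cyclobutane, and the pyranone ring closes 6-endo-trig. C1 is controlled by the C5 stereocentre, since the bridged ring can only form cis to the tether; the spiro centre C2 is controlled by the C6 gem-dimethyl bridge, whose inward methyl group blocks one face of the exocyclic enone, so the phenoxide should enter from the C7 face as reagents do with β-pinene, placing oxygen anti to the gem-dimethyl bridge as in the target, and both enone geometries converge on the same product. The step needs the silyl radical to choose the xanthate over the ynone (thiocarbonyl addition is the faster process and the silane is kept at low concentration), exo attack at the β-carbon (polarity-matched and the only way to a six-membered ring) and kinetic control of the oxa-Michael stage (0 °C, short time, acid quench), because the natural spiro epimer carries the larger CH2 group on the hindered face and need not be the more stable one.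

Step 9
Reactants: 13 spirochromanone
Product: 15 (1R,2R,5S)-5',7'-bis(benzyloxy)-6,6-dimethylspiro[bicyclo[3.1.1]heptane-2,2'-chromane], via chromanol 14 (not isolated)
Conditions: NaBH4, MeOH/THF, 0 °C; solvent switch; then Et3SiH, CF3CO2H, CH2Cl2, −20 °C
Reagents that add atoms: none
Why: Hydride reduction to the chroman-4'-ol and ionic hydrogenation of the resulting trioxygenated benzylic cation (the usual flavan-4-ol to flavan protocol) should remove the C4' oxygen, after which the spiro centre can no longer epimerise by retro-oxa-Michael reaction.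

Step 10
Reactants: 15 dibenzyl spirochroman
Product: 16 (1R,2R,5S)-5',7'-bis(benzyloxy)-8'-bromo-6,6-dimethylspiro[bicyclo[3.1.1]heptane-2,2'-chromane]
Conditions: NBS (1.0 equiv), CH2Cl2, −78 → 0 °C
Reagents that add atoms: N-bromosuccinimide, O=C1CCC(=O)N1Br
Why: Electrophilic bromination should occur at C8', between the ring oxygen and the 7'-benzyloxy group, as is the rule for 5,7-di-O-benzyl flavans, because C6' is flanked by two freely rotating benzyloxy groups.

Step 11
Reactants: 16 C8' bromide
Product: 17 (1R,2R,5S)-5',7'-bis(benzyloxy)-6,6-dimethylspiro[bicyclo[3.1.1]heptane-2,2'-chromane]-8'-carbaldehyde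
Conditions: n-BuLi, THF, −78 °C; then DMF, −78 → 0 °C; 1 M HCl
Reagents that add atoms: N,N-dimethylformamide, CN(C)C=O
Why: Bromine–lithium exchange and formylation of the aryllithium with DMF should place the aldehyde at C8' with the regiochemistry fixed by the bromide.

Step 12
Reactants: 17 dibenzyl aldehyde
Product: 18 (1R,2R,5S)-5',7'-dihydroxy-6,6-dimethylspiro[bicyclo[3.1.1]heptane-2,2'-chromane]-8'-carbaldehyde
Conditions: H2 (1 atm), Pd/C (palladium on carbon), EtOAc, rt
Reagents that add atoms: none
Why: Hydrogenolysis of the two aryl benzyl ethers should be much faster than reduction of the hindered aldehyde, which becomes hydrogen-bonded to the freed 7'-hydroxyl, and the cyclobutane is inert under these conditions.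

Step 13
Reactants: 18 dihydroxy aldehyde
Product: 19 euglobal G3
Conditions: 3-methylbutanoyl chloride, TiCl4, CH2Cl2, −20 → 0 °C; then 1 M HCl
Reagents that add atoms: 3-methylbutanoyl chloride (isovaleryl chloride), CC(C)CC(Cl)=O
Why: Friedel–Crafts C-acylation of the phloroglucinol-type ring can only occur at C6', the single unsubstituted position, which lies between the two free hydroxyl groups.

**Compound list**

1 | (1R,5S)-(+)-nopinone (6,6-dimethylbicyclo[3.1.1]heptan-2-one) | O=C1CC[C@H]2C[C@@H]1C2(C)C | starting material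
2 | (1R,6S)-7,7-dimethyl-2-oxabicyclo[4.1.1]octan-3-one (ring oxygen on the former C1, cis to the C5 chain) | O=C1CC[C@H]2C[C@@H](O1)C2(C)C | intermediate
3 | (1R,6S)-7,7-dimethyl-2-oxabicyclo[4.1.1]octan-3-ol (lactol, both C3 epimers, in equilibrium with the open hydroxy aldehyde) | OC1CC[C@H]2C[C@@H](O1)C2(C)C | intermediate
4 | (1R,3S)-3-(but-3-yn-1-yl)-2,2-dimethylcyclobutan-1-ol (OH and side chain cis) | C#CCC[C@H]1C[C@@H](O)C1(C)C | intermediate
5 | O-[(1R,3S)-3-(but-3-yn-1-yl)-2,2-dimethylcyclobutyl] S-methyl carbonodithioate | C#CCC[C@H]1C[C@@H](OC(=S)SC)C1(C)C | intermediate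
6 | 3,5-bis(benzyloxy)phenol | Oc1cc(OCc2ccccc2)cc(OCc2ccccc2)c1 | starting material
7 | 2,4-bis(benzyloxy)-6-hydroxybenzaldehyde | O=Cc1c(O)cc(OCc2ccccc2)cc1OCc1ccccc1 | intermediate
8 | 2,4-bis(benzyloxy)-6-[(triisopropylsilyl)oxy]benzaldehyde | O=Cc1c(O[Si](C(C)C)(C(C)C)C(C)C)cc(OCc2ccccc2)cc1OCc1ccccc1 | intermediate
9 | propargylic alcohol: aryl-CH(OH)-C≡C-CH2CH2-cyclobutyl xanthate (both carbinol epimers) | OC(C#CCC[C@H]1C[C@@H](OC(=S)SC)C1(C)C)c1c(O[Si](C(C)C)(C(C)C)C(C)C)cc(OCc2ccccc2)cc1OCc1ccccc1 | intermediate
10 | aryl ynone: the ketone of 9 | O=C(C#CCC[C@H]1C[C@@H](OC(=S)SC)C1(C)C)c1c(O[Si](C(C)C)(C(C)C)C(C)C)cc(OCc2ccccc2)cc1OCc1ccccc1 | intermediate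
11 | 1-[2,4-bis(benzyloxy)-6-(triisopropylsilyloxy)phenyl]-2-[(1R,5S)-6,6-dimethylbicyclo[3.1.1]heptan-2-ylidene]ethan-1-one (E/Z mixture) | O=C(C=C1CC[C@H]2C[C@@H]1C2(C)C)c1c(O[Si](C(C)C)(C(C)C)C(C)C)cc(OCc2ccccc2)cc1OCc1ccccc1 | intermediate
12 | 1-[2,4-bis(benzyloxy)-6-hydroxyphenyl]-2-[(1R,5S)-6,6-dimethylbicyclo[3.1.1]heptan-2-ylidene]ethan-1-one (formed as its tetrabutylammonium phenoxide) | O=C(C=C1CC[C@H]2C[C@@H]1C2(C)C)c1c(O)cc(OCc2ccccc2)cc1OCc1ccccc1 | intermediate
13 | (1R,2R,5S)-5',7'-bis(benzyloxy)-6,6-dimethylspiro[bicyclo[3.1.1]heptane-2,2'-chroman]-4'-one (ring oxygen anti to the gem-dimethyl bridge) | O=C1C[C@@]2(CC[C@H]3C[C@@H]2C3(C)C)Oc2cc(OCc3ccccc3)cc(OCc3ccccc3)c21 | intermediate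
14 | the 4'-alcohol of 13 (both C4' epimers) | OC1C[C@@]2(CC[C@H]3C[C@@H]2C3(C)C)Oc2cc(OCc3ccccc3)cc(OCc3ccccc3)c21 | intermediate
15 | (1R,2R,5S)-5',7'-bis(benzyloxy)-6,6-dimethylspiro[bicyclo[3.1.1]heptane-2,2'-chromane] | C1C[C@@]2(CC[C@H]3C[C@@H]2C3(C)C)Oc2cc(OCc3ccccc3)cc(OCc3ccccc3)c21 | intermediate
16 | the 8'-bromo derivative of 15 | C1C[C@@]2(CC[C@H]3C[C@@H]2C3(C)C)Oc2c(Br)c(OCc3ccccc3)cc(OCc3ccccc3)c21 | intermediate
17 | the 8'-carbaldehyde of 15 | C1C[C@@]2(CC[C@H]3C[C@@H]2C3(C)C)Oc2c(C=O)c(OCc3ccccc3)cc(OCc3ccccc3)c21 | intermediate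
18 | (1R,2R,5S)-5',7'-dihydroxy-6,6-dimethylspiro[bicyclo[3.1.1]heptane-2,2'-chromane]-8'-carbaldehyde | C1C[C@@]2(CC[C@H]3C[C@@H]2C3(C)C)Oc2c(C=O)c(O)cc(O)c21 | intermediate
19 | euglobal G3, (1R,2R,5S)-5',7'-dihydroxy-6,6-dimethyl-6'-(3-methylbutanoyl)spiro[bicyclo[3.1.1]heptane-2,2'-chromane]-8'-carbaldehyde | CC(C)CC(=O)c1c(O)c(C=O)c2c(c1O)CC[C@@]1(CC[C@H]3C[C@@H]1C3(C)C)O2 | target

**Step count**

Total: 13 steps. Longest linear sequence: 11 steps (steps 1–3 and 6–13, from nopinone); the aromatic branch is steps 4–5.

**Steps most likely to fail**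

1. Step 8. The silane may transfer hydrogen to the cyclobutyl radical before the strained bridged ring has closed. Silyl radicals may also add to the ynone or to the enone product, and the latter would open the cyclobutane. The spiro configuration may erode by reversible oxa-Michael addition if the fluoride stage is prolonged. The fallback is a radical addition–fragmentation on a vinyl sulfone with no hydrogen donor present, and it sets out from 10. PhSO2Na and AcOH in EtOH should add sulfinate to the ynone β-carbon and give the β-(phenylsulfonyl) enone xanthate F1. Irradiation of F1 with (Bu3Sn)2 in benzene at 80 °C should release the C1 radical, which adds to the sulfonyl-bearing carbon and expels the sulfonyl radical as chain carrier. This gives silyl enone 11, where the route is rejoined at the fluoride stage of step 8.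

2. Step 13. The Lewis acid may ionise the tertiary aryl ether bond at the spiro carbon, after which the cyclobutane opens irreversibly; O-acylation without migration to carbon is a second failure mode. The fallback avoids Lewis acids by an organolithium–Weinreb amide sequence and sets out from 17. Ethylene glycol and PPTS in benzene (Dean–Stark) should give the dioxolane F2. NBS should brominate the only free ring position, C6', to give the bromide F3. n-BuLi at −78 °C followed by N-methoxy-N-methyl-3-methylbutanamide should give the ketone F4. Hydrogenolysis (H2, Pd/C) should give the diol F5, and 1 M HCl in THF should release the aldehyde and return to the route at 19.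

3. Step 9. Acid may cause elimination to the 2H-chromene and ionisation of its allylic tertiary C–O bond, or of the spiro ether itself, with loss of the pinane skeleton. The fallback is a near-neutral hydrazone reduction (Caglioti–Kabalka type) and sets out from 13. TsNHNH2 in MeOH at 60 °C should give the tosylhydrazone F6. Catecholborane in CHCl3 at 0 °C, then NaOAc·3H2O at reflux, should deliver the methylene compound and return to the route at 15.

Further compounds
F1 | step 8 | β-(phenylsulfonyl) enone xanthate: 1-[2,4-bis(benzyloxy)-6-(triisopropylsilyloxy)phenyl]-3-(phenylsulfonyl)-5-[(1S,3R)-cyclobutyl xanthate]pent-2-en-1-one (E/Z mixture) | O=C(C=C(CC[C@H]1C[C@@H](OC(=S)SC)C1(C)C)S(=O)(=O)c1ccccc1)c1c(O[Si](C(C)C)(C(C)C)C(C)C)cc(OCc2ccccc2)cc1OCc1ccccc1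
F2 | step 13 | 8'-(1,3-dioxolan-2-yl) derivative of 15 (dioxolane of 17) | C1C[C@@]2(CC[C@H]3C[C@@H]2C3(C)C)Oc2c(C3OCCO3)c(OCc3ccccc3)cc(OCc3ccccc3)c21
F3 | step 13 | 6'-bromo derivative of F2 | C1C[C@@]2(CC[C@H]3C[C@@H]2C3(C)C)Oc2c(C3OCCO3)c(OCc3ccccc3)c(Br)c(OCc3ccccc3)c21
F4 | step 13 | 6'-(3-methylbutanoyl) derivative of F2 | C1C[C@@]2(CC[C@H]3C[C@@H]2C3(C)C)Oc2c(C3OCCO3)c(OCc3ccccc3)c(C(=O)CC(C)C)c(OCc3ccccc3)c21
F5 | step 13 | 5',7'-dihydroxy-6'-(3-methylbutanoyl)-8'-(1,3-dioxolan-2-yl) spirochroman | C1C[C@@]2(CC[C@H]3C[C@@H]2C3(C)C)Oc2c(C3OCCO3)c(O)c(C(=O)CC(C)C)c(O)c21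
F6 | step 9 | 4-methylbenzenesulfonylhydrazone of 13 | Cc1ccc(cc1)S(=O)(=O)NN=C1C[C@@]2(CC[C@H]3C[C@@H]2C3(C)C)Oc2cc(OCc3ccccc3)cc(OCc3ccccc3)c21
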